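The numbers are made up.

Late on, once starting material has gone, target has the over-reaction step left, with a half-life of 7.2 min in north-east, longer than the run of 2.0 min; so reckon what target pays before that.

    starting material → open intermediate (k1 = 0.098 /s)
    partner → second intermediate (k2 = 0.025 /s)
    open intermediate + second intermediate → target (k3 = 4.3 /M/s)
    starting material + target → side product (k4 = 41 /M/s)
    target → over-reaction product (k5 = 0.0016 /s)
    second intermediate + capture agent → trapped intermediate (k6 = 16 /M/s)

the same everywhere: capture agent 3.60 mM; time 2.0 min
- south-west: starting material 0.012 M (in portions, 4, over 1.5 min); partner 9.60 mM; first portion at the start, last at 1.5 min
- north-west: starting material 0.012 M (fed, over 1.5 min); partner 9.60 mM; all else is in the flask from the start; the feed brings no volume worth counting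
- south-east: starting material 0.012 M; partner 9.60 mM (fed, over 1.5 min); all else is in the flask from the start; the feed brings no volume worth counting
- north-east: starting material 0.012 M; partner 9.60 mM; everything together at the start

- a species is counted by the starting material in it: one side product counts as two
- run time (south-west): 2.0 min

- the best flask by amount of target, in percent of the starting material charged; "all alike" if 1.5 percentage points covers them all (south-west / north-west / south-east / north-east / all alike)
- amount of target at the end, in percent of the starting material charged, south-west
- amount of target at the end, in percent of the starting material charged, north-west
- amount of target at the end, in percent of the starting material charged, south-east
- amount of target at the end, in percent of the starting material charged, north-east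

Reckon the loss rate, not the amounts. Write kS for the constant of starting material + target and kO for the constant of starting material opening. Target in the full charge of north-east starts with a pseudo-first-order loss of 0.492 /s, a half-life of 1.4 s, shorter than the run. Opening then slows that loss: between the portions of south-west, 30.0 s apart, opening by itself takes the rate down to 0.0529 of its value.

Sum the falling rate over the life of a dose d, taking opening as the dose's way out. This gives the exposure E = kS·d/kO. One portion of south-west carries 1.26, the exposure, and standing target keeps e^(-E), here 0.285. The whole charge of north-east carries 5.02, but target made at time t faces only E·e^(-kO·t). That drops under 0.693, a survival above 0.5, after 0.337 min, earlier than the end of the run. In south-west the last portion comes at 1.5 min, and target standing then keeps less. So I rank north-east above south-west, and give no percentages.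

The forecast picks north-east: 15% for south-west, 18% for north-west, 35% for south-east and 37% for north-east, holding that “each late dose costs much of what has accumulated”.

The best flask is north-east at 33.4%; south-west gives 13.4%, north-west 15.8%, and south-east 28.9%, which is 6.1 percentage points under the forecast. South-east still holds 18.8% of its partner at 2.00 min. Now use E on south-west: at 1.50 min, just before the last portion, target stood at 13.0%, and keeping 0.285 means losing 9.3 points. In south-west, side product rose from 24.1% at 1.50 min to 41.5% at 2.00 min, which, counted double, is 8.7 points of target consumed.

Take south-west with capture agent at 0.0014 M. Capture agent does not enter E, so each portion still carries 1.26 and standing target keeps 0.285, and side product should stay ahead of target. The flask gives 17.9% of target, and more side product than target, at 50.2%.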